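**Retrosynthetic overview**

- The target is taken back to its di-tert-butyl ester. Both 4-methoxy-3-methyl-2-pyrone rings are made last, from two methyl ketones, by silyl enol ether annulation with methylmalonyl dichloride (one molecule per ring) and O-methylation.
- The strategy rests on one feature: the two pyrone C-6 atoms sit cis on the adjacent quaternary carbons C-3 and C-4 of the cyclobutane. Joined through an N–N bridge, they form a six-membered 4,5-dihydropyridazine fused to the C-3–C-4 bond, in which each C(CH3)=N unit is a masked acetyl group (pyrone C-6 and C-5).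
- That diazine is disconnected by a tetrazine [4+2] cycloaddition with loss of N2 across the tetrasubstituted C=C of cis-3,4-dimethylcyclobut-3-ene-1,2-dicarboxylic anhydride.
- The cyclobutene anhydride comes from a [2+2] photocycloaddition of 2-butyne and maleic anhydride.
- Ring order: cyclobutane (step 1), temporary diazine (step 2, cleaved in step 3), two pyrones (step 6).

Key step: step 2

Remark: the target has a mirror plane through the midpoints of the C-1–C-2 and C-3–C-4 bonds (meso), so only relative configuration has to be controlled and every isolated intermediate of the main route is achiral. "Configuration A" below means: the two carboxyl-type groups at C-1/C-2 are cis to each other and cis to the methyls at C-3/C-4; the two carbon substituents at C-3/C-4 (azine carbon, acetyl, later pyrone) are cis to each other and on the opposite face.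

**Step 1**
Reactants: 1 2-butyne; 2 maleic anhydride
Product: 3 cis-3,4-dimethylcyclobut-3-ene-1,2-dicarboxylic anhydride (6,7-dimethyl-3-oxabicyclo[3.2.0]hept-6-ene-2,4-dione)
Conditions: hν (medium-pressure Hg lamp, Pyrex), acetophenone (sens.), EtOAc, −30 °C, excess 1
Reagents that add atoms: none
Why: Triplet-sensitised [2+2] photocycloaddition of maleic anhydride to an alkyne is an established route to cyclobutene-1,2-dicarboxylic anhydrides; the cis relation of the two new methine stereocentres is fixed by the five-membered anhydride ring, and excess volatile alkyne should suppress a second addition to the product alkene.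

**Step 2**
Reactants: 3 cis-3,4-dimethylcyclobut-3-ene-1,2-dicarboxylic anhydride; 4 3,6-dimethyl-1,2,4,5-tetrazine
Product: 6 cyclobutane fused on its C-3–C-4 bond to a 3,6-dimethyl-4,5-dihydropyridazine and on its C-1–C-2 bond to the anhydride (configuration A), via bridged tetraaza adduct 5 (not isolated)
Conditions: 4 (1.5 equiv), PhMe (2 M), sealed tube, 110 °C
Reagents that add atoms: none
Why: Proposed new method: the tetrazine should act as the electron-poor 4π partner toward the strained, dialkyl-substituted and therefore comparatively high-lying C=C of 3 in a concerted suprafacial inverse-electron-demand Diels–Alder reaction, and the bridged adduct 5 then expels N2 by retro-[4+2]; the closest known reaction type is the tetrazine cycloaddition with N2 extrusion on cyclopropenes, norbornenes and less substituted cyclobutenes, whereas a fully substituted cyclobutene carrying a fused anhydride has not been used. The six-membered diazine ring is closed by this intermolecular [4+2] cycloaddition, which forms both C–C bonds from the quaternary carbons to the future pyrone C-6 atoms at once, the later loss of N2 only trimming the bicycle to the monocyclic 4,5-dihydropyridazine. The two new quaternary stereocentres are controlled by the suprafacial course (azine carbons cis to each other) and by the folded 3-oxabicyclo[3.2.0]heptene skeleton, whose concave face is blocked by the anhydride so that the diene can only approach the convex face bearing the two methine hydrogens; the azine carbons therefore end trans, and the methyls cis, to the anhydride carbonyls. The selectivity needed is this facial selectivity, secured by the ring fusion, while the open issue is rate at a hindered alkene with a weakly activated dialkyltetrazine, addressed by high concentration and heat, which 3 should tolerate because its fused five-membered ring prevents conrotatory cyclobutene opening. Since both ring-fusion carbons are quaternary, 6 can neither tautomerise to a 1,4-dihydropyridazine nor aromatise, so each C(CH3)=N unit is kept as a masked acetyl group.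

**Step 3**
Reactants: 6 dihydropyridazine-fused cyclobutane anhydride
Product: 7 3,4-diacetyl-3,4-dimethylcyclobutane-1,2-dicarboxylic anhydride (configuration A)
Conditions: O3, CH2Cl2, −78 °C; then N2 purge, warm to rt
Reagents that add atoms: ozone, [O-][O+]=O
Why: Ozonolysis cleaves hydrazone- and azine-type C=N bonds to carbonyl groups, so both C(CH3)=N units should become acetyl groups with the N–N bridge lost as N2; no stereocentre is touched and the anhydride should survive in dry CH2Cl2.

**Step 4**
Reactants: 7 3,4-diacetyl-3,4-dimethylcyclobutane-1,2-dicarboxylic anhydride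
Product: 9 di-tert-butyl 3,4-diacetyl-3,4-dimethylcyclobutane-1,2-dicarboxylate (configuration A), via diacid 8 (not isolated)
Conditions: H2O, THF, 40 °C; evaporate; then Cl3CC(=NH)Ot-Bu (5 equiv), CH2Cl2/cyclohexane, rt
Reagents that add atoms: water, O; tert-butyl 2,2,2-trichloroacetimidate, CC(C)(C)OC(=N)C(Cl)(Cl)Cl
Why: Hydrolysis of the strained cyclic anhydride gives the cis-diacid, and acid-promoted tert-butyl transfer from the trichloroacetimidate esterifies both acids at oxygen without base, which avoids epimerisation of the methine centres and aldol reaction of the cis-diacetyl unit.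

**Step 5**
Reactants: 9 di-tert-butyl 3,4-diacetyl-3,4-dimethylcyclobutane-1,2-dicarboxylate
Product: 10 di-tert-butyl 3,4-dimethyl-3,4-bis[1-(trimethylsilyloxy)ethenyl]cyclobutane-1,2-dicarboxylate (configuration A)
Conditions: Me3SiCl (6 equiv), LiN(i-Pr)2 (2.5 equiv), THF, −78 °C, internal quench; Et3N, pentane work-up
Reagents that add atoms: chlorotrimethylsilane, C[Si](C)(C)Cl
Why: Kinetic enolisation of the methyl ketones with the amide base in the presence of the silyl chloride (silyl enol ether formation with internal quench) should trap each enolate before it can add to the neighbouring acetyl group; enolisation is possible only toward CH3 because the other α-carbon is quaternary, and the hindered ester methines are not deprotonated.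

**Step 6**
Reactants: 10 bis(silyl enol ether); 11 methylmalonyl dichloride (two molecules are consumed, one per enol ether; the second is entered below)
Product: 13 di-tert-butyl 3,4-bis(4-hydroxy-3-methyl-2-oxo-2H-pyran-6-yl)-3,4-dimethylcyclobutane-1,2-dicarboxylate (configuration A), via bis(dioxoacyl chloride) 12 (not isolated)
Conditions: 10 added slowly to 11 (2.5 equiv), Et2O, −78 °C → rt, argon sweep
Reagents that add atoms: methylmalonyl dichloride (second molecule of 11, for the second pyrone ring), CC(C(=O)Cl)C(=O)Cl
Why: C-Acylation of a silyl enol ether by a malonyl dichloride followed by lactonisation of the 3,5-dioxoacyl chloride through the enol oxygen is a known 4-hydroxy-2-pyrone annulation, here run once on each enol ether so that two molecules of 11 are taken up; the ketone carbon becomes pyrone C-6, its former methyl C-5, and each molecule of 11 supplies C-4, C-3 with its methyl and C-2 of one ring, with no new stereocentre in the product.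

**Step 7**
Reactants: 13 bis(4-hydroxy-2-pyrone) di-tert-butyl ester
Product: 14 di-tert-butyl 3,4-bis(4-methoxy-3-methyl-2-oxo-2H-pyran-6-yl)-3,4-dimethylcyclobutane-1,2-dicarboxylate (configuration A)
Conditions: Me2SO4, K2CO3, acetone, 40 °C
Reagents that add atoms: dimethyl sulfate, COS(=O)(=O)OC
Why: O-Alkylation of 4-hydroxy-2-pyrones with dimethyl sulfate and K2CO3 in acetone (Williamson-type methylation of the vinylogous acid) is expected to favour the 4-methoxy-2-pyrone over the 2-methoxy-4-pyrone; the tert-butyl esters and the stereocentres are not affected.

**Step 8**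
Reactants: 14 bis(4-methoxy-2-pyrone) di-tert-butyl ester
Product: 15 3,4-bis(4-methoxy-3-methyl-2-oxo-2H-pyran-6-yl)-3,4-dimethylcyclobutane-1,2-dicarboxylic acid (configuration A; CNP0574758.1)
Conditions: CF3CO2H/CH2Cl2 (1:1), rt
Reagents that add atoms: none
Why: Acidolysis of tert-butyl esters (loss of isobutene through the tert-butyl cation) frees both acids without base, so the cis-diacid cannot epimerise, and the acid-stable methoxypyrones are retained.

**Compound list**

1 | 2-butyne | CC#CC | starting material
2 | maleic anhydride | O=C1C=CC(=O)O1 | starting material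
3 | cis-3,4-dimethylcyclobut-3-ene-1,2-dicarboxylic anhydride | CC1=C(C)[C@H]2C(=O)OC(=O)[C@H]21 | intermediate
4 | 3,6-dimethyl-1,2,4,5-tetrazine | Cc1nnc(C)nn1 | starting material
5 | bridged [4+2] adduct: 1,4-dimethyl-2,3,5,6-tetraazabicyclo[2.2.2]octa-2,5-diene whose C-7–C-8 bond is the dimethylcyclobutane bond, anhydride on the far face | C[C@]12N=N[C@](C)(N=N1)[C@]3(C)[C@H]4C(=O)OC(=O)[C@H]4[C@]23C | intermediate (not isolated)
6 | cyclobutane fused to 3,6-dimethyl-4,5-dihydropyridazine and to the anhydride, configuration A | CC1=NN=C(C)[C@@]2(C)[C@H]3[C@H](C(=O)OC3=O)[C@]21C | intermediate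
7 | 3,4-diacetyl-3,4-dimethylcyclobutane-1,2-dicarboxylic anhydride, configuration A | CC(=O)[C@@]1(C)[C@H]2[C@H](C(=O)OC2=O)[C@]1(C(C)=O)C | intermediate
8 | 3,4-diacetyl-3,4-dimethylcyclobutane-1,2-dicarboxylic acid, configuration A | CC(=O)[C@@]1(C)[C@H](C(=O)O)[C@H](C(=O)O)[C@@]1(C)C(C)=O | intermediate (not isolated)
9 | di-tert-butyl 3,4-diacetyl-3,4-dimethylcyclobutane-1,2-dicarboxylate, configuration A | CC(=O)[C@@]1(C)[C@H](C(=O)OC(C)(C)C)[C@H](C(=O)OC(C)(C)C)[C@@]1(C)C(C)=O | intermediate
10 | di-tert-butyl 3,4-dimethyl-3,4-bis[1-(trimethylsilyloxy)ethenyl]cyclobutane-1,2-dicarboxylate, configuration A | C=C(O[Si](C)(C)C)[C@@]1(C)[C@H](C(=O)OC(C)(C)C)[C@H](C(=O)OC(C)(C)C)[C@@]1(C)C(=C)O[Si](C)(C)C | intermediate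
11 | methylmalonyl dichloride | CC(C(=O)Cl)C(=O)Cl | starting material
12 | di-tert-butyl 3,4-bis(5-chloro-4-methyl-3,5-dioxopentanoyl)-3,4-dimethylcyclobutane-1,2-dicarboxylate, configuration A, side-chain methine centres as a mixture | CC(C(=O)Cl)C(=O)CC(=O)[C@@]1(C)[C@H](C(=O)OC(C)(C)C)[C@H](C(=O)OC(C)(C)C)[C@@]1(C)C(=O)CC(=O)C(C)C(=O)Cl | intermediate (not isolated)
13 | di-tert-butyl 3,4-bis(4-hydroxy-3-methyl-2-oxo-2H-pyran-6-yl)-3,4-dimethylcyclobutane-1,2-dicarboxylate, configuration A | Oc1cc([C@@]2(C)[C@H](C(=O)OC(C)(C)C)[C@H](C(=O)OC(C)(C)C)[C@@]2(C)c2cc(O)c(C)c(=O)o2)oc(=O)c1C | intermediate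
14 | di-tert-butyl 3,4-bis(4-methoxy-3-methyl-2-oxo-2H-pyran-6-yl)-3,4-dimethylcyclobutane-1,2-dicarboxylate, configuration A | COc1cc([C@@]2(C)[C@H](C(=O)OC(C)(C)C)[C@H](C(=O)OC(C)(C)C)[C@@]2(C)c2cc(OC)c(C)c(=O)o2)oc(=O)c1C | intermediate
15 | 3,4-bis(4-methoxy-3-methyl-2-oxo-2H-pyran-6-yl)-3,4-dimethylcyclobutane-1,2-dicarboxylic acid, configuration A | COc1cc([C@@]2(C)[C@H](C(=O)O)[C@H](C(=O)O)[C@@]2(C)c2cc(OC)c(C)c(=O)o2)oc(=O)c1C | target

**Step count and risks**

Total step count: 8. Longest linear sequence: 8 steps (from 2-butyne and maleic anhydride).

Steps most likely to fail: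

1. Step 2 (key step). The cycloaddition may be too slow at the hindered tetrasubstituted alkene, so that thermal decomposition of the tetrazine competes; under forcing conditions the facial selectivity may erode. Running the reaction at 13 kbar in CH2Cl2 at 25 °C would be tried first as a change of conditions only. The fallback uses known reaction types only, sets out from maleic anhydride 2 and comes back at diacid 8; it makes the two quaternary centres in a photochemical step instead of by cycloaddition to a tetrasubstituted alkene. Compound 2 is converted by the 2-aminopyridine-mediated decarboxylative dimerisation in hot acetic acid into dimethylmaleic anhydride F1 (also a commercial compound). Sensitised [2+2] photocycloaddition of this anhydride to commercial 2,5-dimethoxy-2,5-dihydrofuran (COC1C=CC(OC)O1; thioxanthone, MeCN, 365 nm) should give mainly the cis-anti-cis tricyclic anhydride bis-acetal F2. In it the anhydride carbonyl carbons (future acetyl carbons) lie trans, and the methyls cis, to the acetal carbons (future carboxyl carbons). The hindered anhydride is opened with aqueous LiOH to the dilithium dicarboxylate F3. After drying, excess MeLi (Et2O, 0 °C to rt, inverse quench) adds to the lithium carboxylates to give the cis-diacetyl bis-acetal F4; the acetals are inert to these conditions. CrO3/H2SO4 in aqueous acetone (Jones oxidation) then hydrolyses both cyclic acetals and oxidises the resulting bis-lactol to diacid 8, which is esterified as in step 4.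

2. Step 3. Ozone may attack at nitrogen (N-oxide formation) or stop after the first C=N bond, and over-oxidation may set in before both bonds are cleaved. The fallback sets out from 6 and comes back at 9; it cleaves the azine hydrolytically after the ester groups are in place. Compound 6 is opened with H2O/THF to the azine diacid F5 and esterified with the trichloroacetimidate, as in step 4, to the azine di-tert-butyl ester F6. Treatment with excess CuCl2·2H2O in THF/aqueous phosphate buffer (pH 7), in the manner of the copper-promoted hydrolysis of hydrazones, should hydrolyse both C=N bonds. The divalent copper oxidises the liberated hydrazine irreversibly to N2, so that recondensation to the cyclic azine is excluded and 9 is formed directly.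

3. Step 6. The double annulation may stop at one pyrone on the congested bis-enol ether, one molecule of 11 may bridge both enol ethers, and the HCl set free may remove tert-butyl groups. The fallback sets out from 10 and comes back at 13; it builds the pyrones in two stages without a bifunctional acid chloride. Mukaiyama-type C-acylation of 10 with two molecules of the mono-acid chloride ethyl 3-chloro-2-methyl-3-oxopropanoate (CCOC(=O)C(C)C(Cl)=O; ZnCl2 cat., CH2Cl2, 0 °C) cannot bridge and liberates only Me3SiCl. It should give the bis(3,5-dioxo ester) di-tert-butyl 3,4-bis(5-ethoxy-4-methyl-3,5-dioxopentanoyl)-3,4-dimethylcyclobutane-1,2-dicarboxylate F7. Base-mediated lactonisation (DBU, PhMe, 80 °C) with loss of ethanol then gives 13.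

**Further compounds**

F1 | step 2 | dimethylmaleic anhydride (3,4-dimethylfuran-2,5-dione) | CC1=C(C)C(=O)OC1=O
F2 | step 2 | cis-anti-cis photoadduct: 1,2-dimethylcyclobutane-1,2-dicarboxylic anhydride fused on its C-3–C-4 bond to 2,5-dimethoxytetrahydrofuran (acetal carbons as a mixture) | O1C(=O)[C@@]2(C)[C@@H]3C(OC)OC(OC)[C@@H]3[C@@]2(C)C1=O
F3 | step 2 | dilithium salt of the dicarboxylic acid from F2 | [Li+].[Li+].[O-]C(=O)[C@@]1(C)[C@@H]2C(OC)OC(OC)[C@@H]2[C@@]1(C)C([O-])=O
F4 | step 2 | cis-diacetyl bis-acetal: 6,7-diacetyl-2,4-dimethoxy-6,7-dimethyl-3-oxabicyclo[3.2.0]heptane | CC(=O)[C@@]1(C)[C@@H]2C(OC)OC(OC)[C@@H]2[C@@]1(C)C(C)=O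
F5 | step 3 | azine diacid: diacid from opening the anhydride of 6 | CC1=NN=C(C)[C@@]2(C)[C@H](C(=O)O)[C@H](C(=O)O)[C@]21C
F6 | step 3 | azine di-tert-butyl ester: di-tert-butyl ester of F5 | CC1=NN=C(C)[C@@]2(C)[C@H](C(=O)OC(C)(C)C)[C@H](C(=O)OC(C)(C)C)[C@]21C
F7 | step 6 | di-tert-butyl 3,4-bis(5-ethoxy-4-methyl-3,5-dioxopentanoyl)-3,4-dimethylcyclobutane-1,2-dicarboxylate | CCOC(=O)C(C)C(=O)CC(=O)[C@@]1(C)[C@H](C(=O)OC(C)(C)C)[C@H](C(=O)OC(C)(C)C)[C@@]1(C)C(=O)CC(=O)C(C)C(=O)OCC
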